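The pitfall in this pair is to let the clock rank the flasks: epsilon runs twice as long as delta, yet its warm part ends at 20 min.

| setting | violet | epsilon | delta |
|---|---|---|---|
| substrate | 0.099 M | 0.099 M | 0.099 M |
| coupling partner | 1.1 equiv | 1.10 equiv | 1.10 equiv |
| free catalyst | 10 mol% | 5 mol% | 5 mol% |
| temperature | 35 °C |  |  |
| remark | run made earlier | at 35 °C until 20 min, from then on at 5 °C | at 35 °C throughout |
| time |  | 1.0 h | 0.50 h |

- violet (time / min: product / %, substrate / %): 4.00: 5.9, 84.4; 8.00: 11.3, 78.0; 10.0: 15.9, 73.3; 15.0: 24.0, 66.2; 20.0: 31.7, 58.9

(each reading ± 1 percentage point)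

- what was read earlier has a scatter of 1 percentage point, one standard deviation
- the earlier runs do not show what temperature does; that part of a forecast is a guess
- no earlier run changes the charge of free catalyst; that part of a forecast is a guess

* the flask that ends with the higher amount of product, in percent of the substrate charged, or "neither" when 2 percentage points or less lies between them (epsilon / delta / neither)
* final product, as a percentage of the substrate charged, in epsilon
* final product, as a percentage of the substrate charged, in delta

The violet run gains product steadily, and from its first to its last reading this gives a turnover frequency, 0.161 min⁻¹, meaning product formed per minute per unit of catalyst charged. No run changes the loading, so assuming proportion to the catalyst is a guess. With it, delta reaches 24.2 %. Epsilon can then be bracketed. If the cold stopped it dead, epsilon would hold 16.1 %; if the cold cost nothing, it would reach 48.4 %. Delta lies inside that bracket, so the bounds leave the ranking open.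

Tightening needs one comparison of rates. To draw level with delta, epsilon's cold stretch must keep 25.0 % of the warm rate. No run shows temperature, so my own guess is a rule of thumb: halving per 10 °C, taken 3 times across the drop, leaves 12.5 %. That is less than the share required, and it puts epsilon near 20.2 %, behind delta.

The forecast, a little below this reckoning, also stands inside the bracket, with 18.5 % for epsilon, 23.7 % for delta and delta ahead: “Delta wins unless Ea is below about 33 kJ/mol”.

The flasks give 19.5 % in epsilon and 24.5 % in delta, so delta ends higher.

    substrate + free catalyst ⇌ catalyst intermediate A (K = 592 M⁻¹, k = 39.2 M⁻¹ min⁻¹, Ea = 64.0 kJ mol⁻¹, ΔH = −26.0 kJ mol⁻¹)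
    catalyst intermediate A ⇌ catalyst intermediate B (K = 0.270, k = 4.02 min⁻¹, Ea = 83.0 kJ mol⁻¹, ΔH = 0 kJ mol⁻¹)
    coupling partner + catalyst intermediate B ⇌ catalyst intermediate C (K = 6.80 M⁻¹, k = 358 M⁻¹ min⁻¹, Ea = 58.0 kJ mol⁻¹, ΔH = −21.0 kJ mol⁻¹)
    catalyst intermediate C → free catalyst + product (k = 1.56 min⁻¹, Ea = 74.0 kJ mol⁻¹)
    (constants at 35 °C)

Part of what holds delta at 24.5 % is the undoing of catalyst intermediate C into coupling partner and catalyst intermediate B, acting together with the time given: delta gives 84.8 % without that undoing, and 98.2 % left ten times as long. As run, epsilon climbs from 16.8 % at the change of temperature to 19.5 % at the end. Its cold stretch therefore keeps 8.11 % of the rate that the turnover frequency gives, less than the 25.0 % required.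

(The runs are calculated with made-up constants; noise was put on by code.)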